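**Strategy.** Everything rests on deleting the C4 methylene of the chroman: the pyran ring then contracts to a benzofuran-3(2H)-one in which the quaternary C2, flanked by O1 and C3, lies alpha to a ketone and can be installed by asymmetric enolate alkylation. Forward, a Lewis-acid-promoted insertion of the trimethylsilyldiazomethane carbon with 1,2-shift of the aryl carbon creates C3–C4 and C4–C4a at once and delivers the six-membered chroman-3-one while C2 stays untouched. The substrate is the (2R)-2-methylbenzofuranone bearing an allyl acetate arm at C2, the 4-methoxy group, the palmitate ester at the C6 carbinol and a silyl ether at the C7 carbinol as the latent aldehyde.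

Key step: step 9

Remark on configuration: (R) at C2 of the 3-oxo intermediates and (S) in the target denote the same spatial arrangement; only the CIP rank of C3 changes when the ketone is removed.
Remark on design: the acetate arm is carried as an allyl ester, because an ester that needs protic acid for removal would endanger the benzylic silyl ether once the ring is a 2,4-dioxygenated benzyl system; allyl is removed by neutral Pd(0).
Remark on bookkeeping: compounds that supply atoms to the target are numbered; auxiliary reagents are named where used. TiCl4 and BF3·OEt2 are promoters outside the balanced equations and leave in the aqueous work-up. (4-Bromo-3,5-dimethoxyphenyl)methanol is taken as a catalogue compound.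

Step 1
Reactants: 1 (4-bromo-3,5-dimethoxyphenyl)methanol; 2 N-methoxy-N-methylpropanamide
Product: 4 1-[4-(hydroxymethyl)-2,6-dimethoxyphenyl]propan-1-one, via dilithiated aryl alkoxide 3 (not isolated)
Conditions: n-BuLi (2.2 equiv), THF, −78 °C; then 2, −78 → 0 °C; aq. NH4Cl
Reagents that add atoms: 2 N-methoxy-N-methylpropanamide, CCC(=O)N(C)OC
Why: O–H deprotonation and bromine–lithium exchange give the 2,6-dimethoxyaryllithium, and its acylation stops at the ketone because the chelated tetrahedral adduct survives until the quench (halogen–metal exchange, Weinreb ketone synthesis).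

Step 2
Reactants: 4 1-[4-(hydroxymethyl)-2,6-dimethoxyphenyl]propan-1-one; 5 hexadecanoyl chloride
Product: 6 (3,5-dimethoxy-4-propanoylphenyl)methyl hexadecanoate
Conditions: Et3N, DMAP (cat.), CH2Cl2, 0 °C → rt
Reagents that add atoms: 5 hexadecanoyl chloride, CCCCCCCCCCCCCCCC(=O)Cl
Why: DMAP-catalysed acylation of the primary benzylic alcohol installs the final palmitate, which also serves as a Lewis-acid-stable mask for this carbinol.

Step 3
Reactants: 6 (3,5-dimethoxy-4-propanoylphenyl)methyl hexadecanoate; 7 dichloromethyl methyl ether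
Product: 8 (2-formyl-3,5-dimethoxy-4-propanoylphenyl)methyl hexadecanoate
Conditions: 7, TiCl4, CH2Cl2, −20 → 0 °C; then ice / 1 M HCl
Reagents that add atoms: 7 dichloromethyl methyl ether, COC(Cl)Cl; water, O
Why: Rieche formylation; the two equivalent free ring positions are each ortho to one methoxy, para to the other and meta to the ketone, so one regioisomer should form and the first formyl group deactivates the ring against a second.

Step 4
Reactants: 8 (2-formyl-3,5-dimethoxy-4-propanoylphenyl)methyl hexadecanoate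
Product: 9 (2-formyl-3-hydroxy-5-methoxy-4-propanoylphenyl)methyl hexadecanoate
Conditions: BCl3 (1.2 equiv), CH2Cl2, −78 → −20 °C; then H2O
Reagents that add atoms: none
Why: Chelation-controlled aryl methyl ether cleavage; the methoxy group wedged between aldehyde and ketone can receive boron from either carbonyl and should be cleaved ahead of the other one, which only the twisted ketone flanks.

Step 5
Reactants: 9 (2-formyl-3-hydroxy-5-methoxy-4-propanoylphenyl)methyl hexadecanoate
Product: 11 (7-formyl-4-methoxy-2-methyl-3-oxo-2,3-dihydrobenzofuran-6-yl)methyl hexadecanoate (racemic), via alpha-bromoketone 10 (not isolated)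
Conditions: CuBr2 (2.1 equiv), EtOAc/CHCl3, reflux; filter, concentrate; then K2CO3, MeCN, rt
Reagents that add atoms: none
Why: Copper(II) bromide alpha-brominates the ketone through its enol and the ortho phenoxide then displaces bromide in a 5-exo-tet closure (classical coumaranone synthesis); C2 forms racemic here and is reset through the planar enolate in step 8.

Step 6
Reactants: 11 (7-formyl-4-methoxy-2-methyl-3-oxo-2,3-dihydrobenzofuran-6-yl)methyl hexadecanoate
Product: 12 [7-(hydroxymethyl)-4-methoxy-2-methyl-3-oxo-2,3-dihydrobenzofuran-6-yl]methyl hexadecanoate (racemic)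
Conditions: NaBH4 (0.5 equiv), THF/EtOH, −40 °C; AcOH quench
Reagents that add atoms: none
Why: Chemoselective borohydride reduction; the aldehyde should react far faster than the doubly oxygen-conjugated C3 ketone or the ester, and the cold acidic quench avoids base-induced acyl transfer between the neighbouring carbinols.

Step 7
Reactants: 12 [7-(hydroxymethyl)-4-methoxy-2-methyl-3-oxo-2,3-dihydrobenzofuran-6-yl]methyl hexadecanoate
Product: 13 [4-methoxy-2-methyl-3-oxo-7-(triisopropylsilyloxymethyl)-2,3-dihydrobenzofuran-6-yl]methyl hexadecanoate (racemic)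
Conditions: TIPSCl, imidazole, DMF, 0 °C → rt
Reagents that add atoms: triisopropylsilyl chloride, CC(C)[Si](Cl)(C(C)C)C(C)C
Why: Imidazole-mediated silylation of the primary alcohol; the bulky silyl ether has a weakly basic oxygen and is the form in which the future aldehyde carbon faces the Lewis acid.

Step 8
Reactants: 13 [4-methoxy-2-methyl-3-oxo-7-(triisopropylsilyloxymethyl)-2,3-dihydrobenzofuran-6-yl]methyl hexadecanoate; 14 prop-2-enyl 2-bromoacetate
Product: 15 prop-2-enyl 2-[(2R)-6-(hexadecanoyloxymethyl)-4-methoxy-2-methyl-3-oxo-7-(triisopropylsilyloxymethyl)-2,3-dihydrobenzofuran-2-yl]acetate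
Conditions: 14, O-allyl-N-(9-anthracenylmethyl)cinchonidinium bromide (10 mol %), Cs2CO3, toluene, −20 °C, argon
Reagents that add atoms: 14 prop-2-enyl 2-bromoacetate, C=CCOC(=O)CBr
Why: Asymmetric phase-transfer alkylation; the planar 3-oxidobenzofuran enolate is ion-paired with the chiral ammonium cation, which shields one face so that C-alkylation should give the C2 quaternary centre as the (R)-isomer, and the cinchonine-derived pseudoenantiomer is used instead if the sense of induction proves opposite.

Step 9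
Reactants: 15 prop-2-enyl 2-[(2R)-6-(hexadecanoyloxymethyl)-4-methoxy-2-methyl-3-oxo-7-(triisopropylsilyloxymethyl)-2,3-dihydrobenzofuran-2-yl]acetate; 16 trimethylsilyldiazomethane
Product: 18 prop-2-enyl 2-[(2R)-7-(hexadecanoyloxymethyl)-5-methoxy-2-methyl-3-oxo-8-(triisopropylsilyloxymethyl)chroman-2-yl]acetate, via C4-trimethylsilyl chromanone 17 (not isolated)
Conditions: 16 (2 M in hexanes), BF3·OEt2, CH2Cl2, −78 → −30 °C; aq. NaHCO3; then SiO2, wet CH2Cl2, rt
Reagents that add atoms: 16 trimethylsilyldiazomethane, C[Si](C)(C)C=[N+]=[N-]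
Why: BF3 activates the C3 ketone, the diazo carbon adds to give a diazonium alkoxide, and the aryl carbon C3a migrates to that carbon with loss of N2, after which the C4-silyl ketone 17 is protodesilylated on silica to leave C4 as CH2. The closest known reaction is the Lewis-acid-promoted trimethylsilyldiazomethane homologation of 1-indanones and 1-tetralones to the benzo-fused beta-ketones. The six-membered ring arises by a 1,2-shift that enlarges the furanone, not by a cyclisation, so no Baldwin mode applies. No stereocentre is created and C2 is a spectator, so its configuration should be carried over unchanged. The step needs aryl migration in preference to C2 migration and a single insertion: O1 and the 4-methoxy group ortho to the migrating carbon raise its migratory aptitude, the silyl group left beside the new ketone blocks a second addition, and a C2 shift would proceed with retention to a chroman-4-one that gives the same chroman after deoxygenation.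

Step 10
Reactants: 18 prop-2-enyl 2-[(2R)-7-(hexadecanoyloxymethyl)-5-methoxy-2-methyl-3-oxo-8-(triisopropylsilyloxymethyl)chroman-2-yl]acetate
Product: 20 prop-2-enyl 2-[(2S)-7-(hexadecanoyloxymethyl)-5-methoxy-2-methyl-8-(triisopropylsilyloxymethyl)chroman-2-yl]acetate, via tosylhydrazone 19 (not isolated)
Conditions: TsNHNH2, THF/EtOH, 4 Å MS, rt; concentrate; catecholborane, CHCl3, 0 °C; then NaOAc·3H2O, reflux
Reagents that add atoms: none
Why: Caglioti-type deoxygenation in the Kabalka variant; catecholborane reduces the C=N bond, acetate triggers loss of sulfinate, and the alkyl diazene extrudes N2 to leave C3 as CH2 under near-neutral conditions that should spare both esters and the silyl ether.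

Step 11
Reactants: 20 prop-2-enyl 2-[(2S)-7-(hexadecanoyloxymethyl)-5-methoxy-2-methyl-8-(triisopropylsilyloxymethyl)chroman-2-yl]acetate
Product: 21 2-[(2S)-7-(hexadecanoyloxymethyl)-5-methoxy-2-methyl-8-(triisopropylsilyloxymethyl)chroman-2-yl]acetic acid
Conditions: Pd(PPh3)4 (5 mol %), morpholine, THF, rt; pH 4 buffer
Reagents that add atoms: none
Why: Tsuji–Trost deallylation; Pd(0) ionises the allyl ester and morpholine captures the allyl fragment, freeing the acid without acid or base that could harm the palmitate or the electron-rich benzylic silyl ether.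

Step 12
Reactants: 21 2-[(2S)-7-(hexadecanoyloxymethyl)-5-methoxy-2-methyl-8-(triisopropylsilyloxymethyl)chroman-2-yl]acetic acid
Product: 22 S-(4-methylphenyl) 2-[(2S)-7-(hexadecanoyloxymethyl)-5-methoxy-2-methyl-8-(triisopropylsilyloxymethyl)chroman-2-yl]ethanethioate
Conditions: 4-MeC6H4SH, DCC, DMAP (cat.), CH2Cl2, 0 °C → rt
Reagents that add atoms: 4-methylbenzenethiol, Cc1ccc(S)cc1
Why: Steglich-type thioesterification converts the acid into the aryl thioester that the following coupling needs as acyl donor.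

Step 13
Reactants: 22 S-(4-methylphenyl) 2-[(2S)-7-(hexadecanoyloxymethyl)-5-methoxy-2-methyl-8-(triisopropylsilyloxymethyl)chroman-2-yl]ethanethioate; 23 (2-methylprop-1-en-1-yl)boronic acid
Product: 24 [(2S)-5-methoxy-2-methyl-2-(4-methyl-2-oxopent-3-en-1-yl)-8-(triisopropylsilyloxymethyl)chroman-7-yl]methyl hexadecanoate
Conditions: 23, Pd2(dba)3 (cat.), tri(2-furyl)phosphine, CuTC, THF, 50 °C
Reagents that add atoms: 23 (2-methylprop-1-en-1-yl)boronic acid, CC(C)=CB(O)O
Why: Liebeskind–Srogl coupling; Pd inserts into the acyl C–S bond, copper thiophenecarboxylate binds the thiolate and relays the alkenyl group from boron, and reductive elimination gives the enone under neutral conditions, with the thiolate held on copper so that it cannot add to the enone.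

Step 14
Reactants: 24 [(2S)-5-methoxy-2-methyl-2-(4-methyl-2-oxopent-3-en-1-yl)-8-(triisopropylsilyloxymethyl)chroman-7-yl]methyl hexadecanoate
Product: 25 [(2S)-8-(hydroxymethyl)-5-methoxy-2-methyl-2-(4-methyl-2-oxopent-3-en-1-yl)chroman-7-yl]methyl hexadecanoate
Conditions: HF·pyridine, pyridine, THF, 0 °C → rt
Reagents that add atoms: none
Why: Fluoride cleavage of the silyl ether; the buffered reagent avoids a free alkoxide and thus migration of the palmitoyl group to the neighbouring carbinol.

Step 15
Reactants: 25 [(2S)-8-(hydroxymethyl)-5-methoxy-2-methyl-2-(4-methyl-2-oxopent-3-en-1-yl)chroman-7-yl]methyl hexadecanoate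
Product: 26 [(2S)-8-formyl-5-methoxy-2-methyl-2-(4-methyl-2-oxopent-3-en-1-yl)chroman-7-yl]methyl hexadecanoate
Conditions: MnO2 (activated), CH2Cl2, rt
Reagents that add atoms: none
Why: Manganese dioxide oxidation of the electron-rich benzylic alcohol should stop at the aldehyde and leave the enone, the ester and C2 untouched.

**Compound list**

1 | (4-bromo-3,5-dimethoxyphenyl)methanol | OCc1cc(OC)c(Br)c(OC)c1 | starting material
2 | N-methoxy-N-methylpropanamide | CCC(=O)N(C)OC | starting material
3 | lithium (4-lithio-3,5-dimethoxyphenyl)methanolate | [Li]OCc1cc(OC)c([Li])c(OC)c1 | intermediate (not isolated)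
4 | 1-[4-(hydroxymethyl)-2,6-dimethoxyphenyl]propan-1-one | CCC(=O)c1c(OC)cc(CO)cc1OC | intermediate
5 | hexadecanoyl chloride | CCCCCCCCCCCCCCCC(=O)Cl | starting material
6 | (3,5-dimethoxy-4-propanoylphenyl)methyl hexadecanoate | CCCCCCCCCCCCCCCC(=O)OCc1cc(OC)c(C(=O)CC)c(OC)c1 | intermediate
7 | dichloromethyl methyl ether | COC(Cl)Cl | starting material
8 | (2-formyl-3,5-dimethoxy-4-propanoylphenyl)methyl hexadecanoate | CCCCCCCCCCCCCCCC(=O)OCc1cc(OC)c(C(=O)CC)c(OC)c1C=O | intermediate
9 | (2-formyl-3-hydroxy-5-methoxy-4-propanoylphenyl)methyl hexadecanoate | CCCCCCCCCCCCCCCC(=O)OCc1cc(OC)c(C(=O)CC)c(O)c1C=O | intermediate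
10 | [4-(2-bromopropanoyl)-2-formyl-3-hydroxy-5-methoxyphenyl]methyl hexadecanoate (racemic) | CCCCCCCCCCCCCCCC(=O)OCc1cc(OC)c(C(=O)C(C)Br)c(O)c1C=O | intermediate (not isolated)
11 | (7-formyl-4-methoxy-2-methyl-3-oxo-2,3-dihydrobenzofuran-6-yl)methyl hexadecanoate (racemic) | CCCCCCCCCCCCCCCC(=O)OCc1cc(OC)c2c(c1C=O)OC(C)C2=O | intermediate
12 | [7-(hydroxymethyl)-4-methoxy-2-methyl-3-oxo-2,3-dihydrobenzofuran-6-yl]methyl hexadecanoate (racemic) | CCCCCCCCCCCCCCCC(=O)OCc1cc(OC)c2c(c1CO)OC(C)C2=O | intermediate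
13 | [4-methoxy-2-methyl-3-oxo-7-(triisopropylsilyloxymethyl)-2,3-dihydrobenzofuran-6-yl]methyl hexadecanoate (racemic) | CCCCCCCCCCCCCCCC(=O)OCc1cc(OC)c2c(c1CO[Si](C(C)C)(C(C)C)C(C)C)OC(C)C2=O | intermediate
14 | prop-2-enyl 2-bromoacetate | C=CCOC(=O)CBr | starting material
15 | prop-2-enyl 2-[(2R)-6-(hexadecanoyloxymethyl)-4-methoxy-2-methyl-3-oxo-7-(triisopropylsilyloxymethyl)-2,3-dihydrobenzofuran-2-yl]acetate | CCCCCCCCCCCCCCCC(=O)OCc1cc(OC)c2c(c1CO[Si](C(C)C)(C(C)C)C(C)C)O[C@](C)(CC(=O)OCC=C)C2=O | intermediate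
16 | trimethylsilyldiazomethane | C[Si](C)(C)C=[N+]=[N-] | starting material
17 | prop-2-enyl 2-[(2R)-7-(hexadecanoyloxymethyl)-5-methoxy-2-methyl-3-oxo-8-(triisopropylsilyloxymethyl)-4-(trimethylsilyl)chroman-2-yl]acetate (C4 epimers) | CCCCCCCCCCCCCCCC(=O)OCc1cc(OC)c2c(c1CO[Si](C(C)C)(C(C)C)C(C)C)O[C@](C)(CC(=O)OCC=C)C(=O)C2[Si](C)(C)C | intermediate (not isolated)
18 | prop-2-enyl 2-[(2R)-7-(hexadecanoyloxymethyl)-5-methoxy-2-methyl-3-oxo-8-(triisopropylsilyloxymethyl)chroman-2-yl]acetate | CCCCCCCCCCCCCCCC(=O)OCc1cc(OC)c2c(c1CO[Si](C(C)C)(C(C)C)C(C)C)O[C@](C)(CC(=O)OCC=C)C(=O)C2 | intermediate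
19 | prop-2-enyl 2-[(2R)-7-(hexadecanoyloxymethyl)-5-methoxy-2-methyl-3-[(4-methylphenyl)sulfonylhydrazinylidene]-8-(triisopropylsilyloxymethyl)chroman-2-yl]acetate | CCCCCCCCCCCCCCCC(=O)OCc1cc(OC)c2c(c1CO[Si](C(C)C)(C(C)C)C(C)C)O[C@](C)(CC(=O)OCC=C)C(=NNS(=O)(=O)c3ccc(C)cc3)C2 | intermediate (not isolated)
20 | prop-2-enyl 2-[(2S)-7-(hexadecanoyloxymethyl)-5-methoxy-2-methyl-8-(triisopropylsilyloxymethyl)chroman-2-yl]acetate | CCCCCCCCCCCCCCCC(=O)OCc1cc(OC)c2c(c1CO[Si](C(C)C)(C(C)C)C(C)C)O[C@](C)(CC(=O)OCC=C)CC2 | intermediate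
21 | 2-[(2S)-7-(hexadecanoyloxymethyl)-5-methoxy-2-methyl-8-(triisopropylsilyloxymethyl)chroman-2-yl]acetic acid | CCCCCCCCCCCCCCCC(=O)OCc1cc(OC)c2c(c1CO[Si](C(C)C)(C(C)C)C(C)C)O[C@](C)(CC(=O)O)CC2 | intermediate
22 | S-(4-methylphenyl) 2-[(2S)-7-(hexadecanoyloxymethyl)-5-methoxy-2-methyl-8-(triisopropylsilyloxymethyl)chroman-2-yl]ethanethioate | CCCCCCCCCCCCCCCC(=O)OCc1cc(OC)c2c(c1CO[Si](C(C)C)(C(C)C)C(C)C)O[C@](C)(CC(=O)Sc3ccc(C)cc3)CC2 | intermediate
23 | (2-methylprop-1-en-1-yl)boronic acid | CC(C)=CB(O)O | starting material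
24 | [(2S)-5-methoxy-2-methyl-2-(4-methyl-2-oxopent-3-en-1-yl)-8-(triisopropylsilyloxymethyl)chroman-7-yl]methyl hexadecanoate | CCCCCCCCCCCCCCCC(=O)OCc1cc(OC)c2c(c1CO[Si](C(C)C)(C(C)C)C(C)C)O[C@](C)(CC(=O)C=C(C)C)CC2 | intermediate
25 | [(2S)-8-(hydroxymethyl)-5-methoxy-2-methyl-2-(4-methyl-2-oxopent-3-en-1-yl)chroman-7-yl]methyl hexadecanoate | CCCCCCCCCCCCCCCC(=O)OCc1cc(OC)c2c(c1CO)O[C@](C)(CC(=O)C=C(C)C)CC2 | intermediate
26 | [(2S)-8-formyl-5-methoxy-2-methyl-2-(4-methyl-2-oxopent-3-en-1-yl)chroman-7-yl]methyl hexadecanoate | CCCCCCCCCCCCCCCC(=O)OCc1cc(OC)c2c(c1C=O)O[C@](C)(CC(=O)C=C(C)C)CC2 | target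

**Totals.** Total step count: 15. Longest linear sequence: 15 steps (1 to 26).

**Steps most likely to fail, in order: step 9, step 8, step 10.**

Step 9. The bulky diazoalkane may add too slowly to a hindered carbonyl that two conjugated oxygen donors deactivate, so that the Lewis acid consumes the reagent first, or forcing may strip the silyl ether. The fallback sets out from 15. Non-basic Takai–Lombardo methylenation (Zn, CH2Br2, TiCl4, THF), which leaves esters alone, should give prop-2-enyl 2-[(2R)-6-(hexadecanoyloxymethyl)-4-methoxy-2-methyl-3-methylidene-7-(triisopropylsilyloxymethyl)-2,3-dihydrobenzofuran-2-yl]acetate F1. Hydroxy(tosyloxy)iodobenzene in aqueous methanol at 0 °C then adds iodine(III) to the terminal CH2, solvent captures the benzylic cation at C3, and the aryl carbon shifts to the exocyclic carbon as iodobenzene leaves. This established oxidative ring expansion of 1-methylene benzo-fused rings forms the same two bonds and returns to the route at 18.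

Step 8. The ion pair may discriminate the two enolate faces poorly, or alkylation may go to oxygen. The fallback sets out from 13 and returns at 15.
- NaHMDS and allyl chloroformate (THF, −78 °C) should give the enol carbonate [4-methoxy-2-methyl-3-(prop-2-enoxycarbonyloxy)-7-(triisopropylsilyloxymethyl)benzofuran-6-yl]methyl hexadecanoate F2.
- Pd2(dba)3 with a chiral Trost ligand, its enantiomer chosen for the (R)-product, effects decarboxylative asymmetric allylic alkylation to [(2R)-4-methoxy-2-methyl-3-oxo-2-(prop-2-enyl)-7-(triisopropylsilyloxymethyl)-2,3-dihydrobenzofuran-6-yl]methyl hexadecanoate F3.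
- OsO4/NaIO4 with 2,6-lutidine cleaves the terminal alkene to [(2R)-4-methoxy-2-methyl-3-oxo-2-(2-oxoethyl)-7-(triisopropylsilyloxymethyl)-2,3-dihydrobenzofuran-6-yl]methyl hexadecanoate F4.
- Pinnick oxidation gives 2-[(2R)-6-(hexadecanoyloxymethyl)-4-methoxy-2-methyl-3-oxo-7-(triisopropylsilyloxymethyl)-2,3-dihydrobenzofuran-2-yl]acetic acid F5.
- Allyl bromide with KHCO3 in DMF gives 15.

Step 10. The hydrazone or diazene stage may open the ring by expelling the C2 aryloxy group, or the hydrazone may form slowly beside the quaternary centre. The fallback sets out from 18. KHMDS and PhNTf2 (THF, −78 °C; enolisation is possible only towards C4) should give prop-2-enyl 2-[(2R)-7-(hexadecanoyloxymethyl)-5-methoxy-2-methyl-8-(triisopropylsilyloxymethyl)-3-(trifluoromethylsulfonyloxy)-2H-chromen-2-yl]acetate F6. Pd(OAc)2/PPh3 with HCO2H/Et3N in DMF reduces the C–OTf bond and cleaves the allyl ester in the same operation, giving 2-[(2R)-7-(hexadecanoyloxymethyl)-5-methoxy-2-methyl-8-(triisopropylsilyloxymethyl)-2H-chromen-2-yl]acetic acid F7. Hydrogenation over Wilkinson's catalyst saturates C3=C4 without benzylic hydrogenolysis and rejoins the route at 21.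

**Further compounds**

F1 | step 9 | prop-2-enyl 2-[(2R)-6-(hexadecanoyloxymethyl)-4-methoxy-2-methyl-3-methylidene-7-(triisopropylsilyloxymethyl)-2,3-dihydrobenzofuran-2-yl]acetate | CCCCCCCCCCCCCCCC(=O)OCc1cc(OC)c2c(c1CO[Si](C(C)C)(C(C)C)C(C)C)O[C@](C)(CC(=O)OCC=C)C2=C
F2 | step 8 | [4-methoxy-2-methyl-3-(prop-2-enoxycarbonyloxy)-7-(triisopropylsilyloxymethyl)benzofuran-6-yl]methyl hexadecanoate | CCCCCCCCCCCCCCCC(=O)OCc1cc(OC)c2c(OC(=O)OCC=C)c(C)oc2c1CO[Si](C(C)C)(C(C)C)C(C)C
F3 | step 8 | [(2R)-4-methoxy-2-methyl-3-oxo-2-(prop-2-enyl)-7-(triisopropylsilyloxymethyl)-2,3-dihydrobenzofuran-6-yl]methyl hexadecanoate | CCCCCCCCCCCCCCCC(=O)OCc1cc(OC)c2c(c1CO[Si](C(C)C)(C(C)C)C(C)C)O[C@](C)(CC=C)C2=O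
F4 | step 8 | [(2R)-4-methoxy-2-methyl-3-oxo-2-(2-oxoethyl)-7-(triisopropylsilyloxymethyl)-2,3-dihydrobenzofuran-6-yl]methyl hexadecanoate | CCCCCCCCCCCCCCCC(=O)OCc1cc(OC)c2c(c1CO[Si](C(C)C)(C(C)C)C(C)C)O[C@](C)(CC=O)C2=O
F5 | step 8 | 2-[(2R)-6-(hexadecanoyloxymethyl)-4-methoxy-2-methyl-3-oxo-7-(triisopropylsilyloxymethyl)-2,3-dihydrobenzofuran-2-yl]acetic acid | CCCCCCCCCCCCCCCC(=O)OCc1cc(OC)c2c(c1CO[Si](C(C)C)(C(C)C)C(C)C)O[C@](C)(CC(=O)O)C2=O
F6 | step 10 | prop-2-enyl 2-[(2R)-7-(hexadecanoyloxymethyl)-5-methoxy-2-methyl-8-(triisopropylsilyloxymethyl)-3-(trifluoromethylsulfonyloxy)-2H-chromen-2-yl]acetate | CCCCCCCCCCCCCCCC(=O)OCc1cc(OC)c2c(c1CO[Si](C(C)C)(C(C)C)C(C)C)O[C@](C)(CC(=O)OCC=C)C(OS(=O)(=O)C(F)(F)F)=C2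
F7 | step 10 | 2-[(2R)-7-(hexadecanoyloxymethyl)-5-methoxy-2-methyl-8-(triisopropylsilyloxymethyl)-2H-chromen-2-yl]acetic acid | CCCCCCCCCCCCCCCC(=O)OCc1cc(OC)c2c(c1CO[Si](C(C)C)(C(C)C)C(C)C)O[C@](C)(CC(=O)O)C=C2
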